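**Retrosynthetic overview**
- Ardisiphenol C ⇒ the corresponding benzene-1,2,4-triyl triacetate. Only the two exposed acetates are removed at the end; the acetate wedged between the chain and the neighbouring oxygen stays.
- Triacetate ⇒ 6-alkylbenzene-1,2,4-triol, the aromatic tautomer of a 6-alkylcyclohexane-1,2,4-trione ⇒ Dieckmann disconnection (ring C5–C6, phenyl acetate numbering) to an acyclic 2,5-diketo ester.
- Key bond (ring C1–C2): 2,5-diketo ester ⇒ ethoxalyl anion (Breslow intermediate of ethyl glyoxylate) + β-carbon of a methyl enone (Stetter reaction).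
- Enone ⇒ methyl linoleate + acetonylidene ylide. Linoleate C1 becomes the chain-bearing ring carbon, and C2–C18 arrive as the intact (8Z,11Z)-C17 chain.
- Ring order: there is one ring only, the arene, closed in step 3.

Assumption: the target has no stereocentre, so "single enantiomer" is read as the single (8Z,11Z) geometrical isomer. Both Z-alkenes come with methyl linoleate and are never touched.

**Step 1**
Reactants: 1 methyl linoleate; 2 1-(triphenyl-λ5-phosphanylidene)propan-2-one
Product: 4 (3E,12Z,15Z)-henicosa-3,12,15-trien-2-one, via linoleyl aldehyde 3 (not isolated)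
Conditions: DIBAL-H (1.05 equiv), CH2Cl2, −78 °C; MeOH quench; then 2 (1.5 equiv), −78 → 40 °C; aq. Rochelle salt
Reagents that add atoms: 1-(triphenyl-λ5-phosphanylidene)propan-2-one (2), CC(=O)C=P(c1ccccc1)(c1ccccc1)c1ccccc1
Why: Partial ester reduction stops at the aluminium hemiacetal at −78 °C and the released aldehyde is trapped in the same flask by the stabilised ylide (one-pot DIBAL reduction/Wittig olefination, E-selective); the new alkene geometry does not matter because both carbons end up in the arene, and the skipped Z,Z-diene is inert.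

**Step 2**
Reactants: 4 (3E,12Z,15Z)-henicosa-3,12,15-trien-2-one; 5 ethyl glyoxylate
Product: 7 ethyl (11Z,14Z)-2-oxo-3-(2-oxopropyl)icosa-11,14-dienoate (racemic at C3), via Breslow enaminol 6 (not isolated)
Conditions: 5 (3 equiv, freshly cracked, slow addition), 3-benzyl-5-(2-hydroxyethyl)-4-methylthiazolium chloride (20 mol %), Et3N (50 mol %), EtOH, 70 °C, Ar
Reagents that add atoms: ethyl glyoxylate (5), CCOC(=O)C=O
Why: Stetter reaction: the thiazolylidene adds to the non-enolisable, very electrophilic aldehyde 5 and the ester-acidified C–H shifts to give enaminol 6, an ethoxalyl (acyl) anion equivalent that adds 1,4 to the β-carbon of 4, joining two natively electrophilic carbons, while competing benzoin adducts are reversible and drain into the irreversible 1,4-adduct (glyoxyl-type aldehydes are competent Stetter donors); the polar, radical-free conditions spare the bis-allylic CH2, and the new C3 stereocentre forms racemic and disappears in step 3.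

**Step 3**
Reactants: 7 ethyl (11Z,14Z)-2-oxo-3-(2-oxopropyl)icosa-11,14-dienoate; 8 acetic anhydride
Product: 10 6-[(8Z,11Z)-heptadeca-8,11-dien-1-yl]benzene-1,2,4-triyl triacetate, via benzenetriol 9 (not isolated)
Conditions: KOtBu (4 equiv), THF (0.02 M), 0 °C → rt, Ar; then Ac2O (8 equiv), 0 °C → rt
Reagents that add atoms: acetic anhydride (8), CC(=O)OC(C)=O
Why: Proposed new method: excess tert-butoxide first enolises the acidic C3–H, so the 2-keto group is masked as its enolate and the textbook 1,4-diketone → cyclopentenone aldol is shut off (any aldolate formed cannot dehydrate as an alkoxide and reverts), leaving the methyl-ketone enolate only the 6-exo attack on the activated ester (Dieckmann condensation; closest known types are oxalate-based cyclic 1,2,4-trione syntheses and Michael–Claisen routes to cyclohexane-1,3-diones), and because the resulting cyclohexane-1,2,4-trione is the keto tautomer of 9, irreversible aromatisation to the triphenoxide drives the closure and erases C3, after which Ac2O traps the air-sensitive salt as stable 10.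

**Step 4**
Reactants: 10 6-[(8Z,11Z)-heptadeca-8,11-dien-1-yl]benzene-1,2,4-triyl triacetate
Product: 11 ardisiphenol C, 2-[(8Z,11Z)-heptadeca-8,11-dien-1-yl]-4,6-dihydroxyphenyl acetate
Conditions: Novozym 435 (immobilised Candida antarctica lipase B), n-BuOH (10 equiv), MTBE, 40 °C, Ar, stopped at the monoacetate (HPLC control)
Reagents that add atoms: none
Why: Regioselective lipase-catalysed alcoholysis of aryl acetates: the C4 and C2 acetates are exposed and are esters of the better leaving phenols, whereas the C1 acetate is flanked by the C17 chain and an oxygen substituent and is the ester of the least acidic phenol, so it is cleaved last, and the neutral medium forms no phenoxide, which suppresses 1,2-acyl migration and leaves the Z-alkenes untouched.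

**Compound list**
1 | methyl linoleate, methyl (9Z,12Z)-octadeca-9,12-dienoate | CCCCC/C=C\C/C=C\CCCCCCCC(=O)OC | starting material
2 | 1-(triphenyl-λ5-phosphanylidene)propan-2-one | CC(=O)C=P(c1ccccc1)(c1ccccc1)c1ccccc1 | starting material
3 | linoleyl aldehyde, (9Z,12Z)-octadeca-9,12-dienal | CCCCC/C=C\C/C=C\CCCCCCCC=O | intermediate
4 | (3E,12Z,15Z)-henicosa-3,12,15-trien-2-one | CCCCC/C=C\C/C=C\CCCCCCC/C=C/C(C)=O | intermediate
5 | ethyl glyoxylate | CCOC(=O)C=O | starting material
6 | Breslow enaminol, ethyl 2-[3-benzyl-5-(2-hydroxyethyl)-4-methyl-1,3-thiazol-2(3H)-ylidene]-2-hydroxyacetate | CCOC(=O)C(O)=C1SC(CCO)=C(C)N1Cc1ccccc1 | intermediate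
7 | ethyl (11Z,14Z)-2-oxo-3-(2-oxopropyl)icosa-11,14-dienoate (racemic at C3) | CCCCC/C=C\C/C=C\CCCCCCCC(CC(C)=O)C(=O)C(=O)OCC | intermediate
8 | acetic anhydride | CC(=O)OC(C)=O | starting material
9 | 6-[(8Z,11Z)-heptadeca-8,11-dien-1-yl]benzene-1,2,4-triol (in the flask as its tripotassium salt) | CCCCC/C=C\C/C=C\CCCCCCCc1cc(O)cc(O)c1O | intermediate
10 | 6-[(8Z,11Z)-heptadeca-8,11-dien-1-yl]benzene-1,2,4-triyl triacetate | CCCCC/C=C\C/C=C\CCCCCCCc1cc(OC(C)=O)cc(OC(C)=O)c1OC(C)=O | intermediate
11 | ardisiphenol C, 2-[(8Z,11Z)-heptadeca-8,11-dien-1-yl]-4,6-dihydroxyphenyl acetate | CCCCC/C=C\C/C=C\CCCCCCCc1cc(O)cc(O)c1OC(C)=O | target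

**Total step count:** 4. **Longest linear sequence:** 4 (from methyl linoleate).

**Three steps most likely to fail**

Step 2 (intermolecular Stetter reaction). The ester-stabilised Breslow intermediate is a weak nucleophile and the β-alkyl enone is a sluggish acceptor, so glyoxylate self-condensation or aldol at the methyl ketone may win.
- The fallback sets out from 4 and comes back at 7, replacing the catalytic acyl anion by a stoichiometric masked one.
- Commercial ethyl 1,3-dithiane-2-carboxylate is deprotonated (LDA, THF, −78 °C) and added 1,4 to 4, with a cold quench. This gives ethyl 2-[(12Z,15Z)-2-oxohenicosa-12,15-dien-4-yl]-1,3-dithiane-2-carboxylate F1.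
- F1 is unmasked non-oxidatively (MeI, CaCO3, aq. MeCN, 45 °C; alkene-safe) to 7.

Step 3 (Dieckmann closure versus five-ring aldol). If the cyclopentenone or oligomers dominate, the order of the two ring bonds is reversed, so that no 1,4-diketone carrying a free methyl ketone ever exists.
- The fallback sets out from 4 and comes back at 9, which is acetylated in the same flask to 10.
- 4 is deprotonated at its methyl group (LiHMDS, 2.2 equiv, THF, −78 °C) and acylated with methyl dimethoxyacetate (crossed Claisen). This gives (5E,14Z,17Z)-1,1-dimethoxytricosa-5,14,17-triene-2,4-dione F2.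
- Aqueous formic acid frees (5E,14Z,17Z)-2,4-dioxotricosa-5,14,17-trienal F3.
- An intramolecular Stetter reaction (triazolium or thiazolium salt, iPr2NEt, THF) closes the same C1–C2 ring bond 6-exo.
- The resulting trione tautomerises to 9, and Ac2O/Et3N is added before exposure to air.

Step 4 (regioselective removal of two of three acetates). The enzyme may stop at a diacetate, over-run to the triol, or allow acyl migration. The fallback sets out from 10 and comes back at 11, replacing selective deprotection by selective protection.
- Degassed K2CO3/MeOH strips 10 to 9.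
- TBSCl (2.1 equiv), imidazole, DMF, 0 °C silylates the two less hindered phenols. This gives 2,4-bis[(tert-butyldimethylsilyl)oxy]-6-[(8Z,11Z)-heptadeca-8,11-dien-1-yl]phenol F4.
- Ac2O, Et3N, DMAP, CH2Cl2 acetylates the remaining hindered phenol. This gives 2,4-bis[(tert-butyldimethylsilyl)oxy]-6-[(8Z,11Z)-heptadeca-8,11-dien-1-yl]phenyl acetate F5.
- HF·pyridine, THF, 0 °C (acidic, so no phenoxide and no acetyl shift) releases 11.

**Further compounds**
F1 | step 2 | ethyl 2-[(12Z,15Z)-2-oxohenicosa-12,15-dien-4-yl]-1,3-dithiane-2-carboxylate | CCCCC/C=C\C/C=C\CCCCCCCC(CC(C)=O)C1(C(=O)OCC)SCCCS1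
F2 | step 3 | (5E,14Z,17Z)-1,1-dimethoxytricosa-5,14,17-triene-2,4-dione | CCCCC/C=C\C/C=C\CCCCCCC/C=C/C(=O)CC(=O)C(OC)OC
F3 | step 3 | (5E,14Z,17Z)-2,4-dioxotricosa-5,14,17-trienal | CCCCC/C=C\C/C=C\CCCCCCC/C=C/C(=O)CC(=O)C=O
F4 | step 4 | 2,4-bis[(tert-butyldimethylsilyl)oxy]-6-[(8Z,11Z)-heptadeca-8,11-dien-1-yl]phenol | CCCCC/C=C\C/C=C\CCCCCCCc1cc(O[Si](C)(C)C(C)(C)C)cc(O[Si](C)(C)C(C)(C)C)c1O
F5 | step 4 | 2,4-bis[(tert-butyldimethylsilyl)oxy]-6-[(8Z,11Z)-heptadeca-8,11-dien-1-yl]phenyl acetate | CCCCC/C=C\C/C=C\CCCCCCCc1cc(O[Si](C)(C)C(C)(C)C)cc(O[Si](C)(C)C(C)(C)C)c1OC(C)=O
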